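**Remarks before the route**

- Abbreviations: MOM = methoxymethyl; geranyl = (2E)-3,7-dimethylocta-2,6-dien-1-yl; prenyl = 3-methylbut-2-en-1-yl. Flavonoid numbering is used (O1, C2, C3, C4, C4a, C5 to C8, C8a; ring B C1' to C6').
- The target is the 2,3-trans (2R,3R) isomer defined by the SMILES string.
- Assumption: (S)-BINAP is assigned to the required C2 configuration by analogy with the facial sense of rhodium–BINAP aryl additions to cyclic enones and 4-pyridones; if a model reaction shows the opposite sense, (R)-BINAP is used instead.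

**Retrosynthetic overview**

1. Target ⇐ removal of four aryl MOM ethers from the tetra-MOM flavanonol.
2. Flavanonol ⇐ one-flask union of three components at ring C: a flat 6-geranyl-8-prenyl-5,7-bis(MOM-oxy)chromone (rings A and C), the arylzinc of 3,5-bis(MOM-oxy)anisole (ring B, metalated between its two acetal oxygens) and one electrophilic oxygen atom (DMDO). This forms C2–C1', sets C2 and C3 and installs the C3 hydroxyl.
3. Enabling feature: the O1–C2=C3–C4=O vinylogous ester of the γ-pyranone ring C. C2 is both the β-carbon of the C4 ketone and the O1-bearing carbon (aryl acceptor); C3 is the α-carbon, which emerges as an enol silyl ether ready for oxygenation.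
4. Chromone ⇐ enaminone cyclisation of a 2-hydroxyacetophenone (ring C closed through O1–C2). Ring A ⇐ phloroglucinol: its one unprotected oxygen (O1) carries a 1,1-dimethylallyl group that becomes the C8 prenyl by Claisen rearrangement, and the C6 geranyl and C4a acetyl groups come from two directed ortho-metalations.
5. Ring order: rings A and B are bought as benzene derivatives; ring C is built flat in step 7 and converted into the stereogenic dihydropyranone in step 9.

Key step: step 9

**Route**

Step 1
Reactants: 1 phloroglucinol (benzene-1,3,5-triol)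
Product: 2 3,5-bis(methoxymethoxy)phenol
Conditions: NaH (2.0 equiv), MOMCl (2.0 equiv), DMF, 0 °C to 20 °C; chromatography, mono- and tris-ethers recycled
Reagents that add atoms: chloromethyl methyl ether (MOMCl), COCCl
Why: Williamson-type MOM protection of a threefold-symmetric triol with two equivalents should give the bis-ether as the main component of a statistical mixture, and because the three hydroxyls are equivalent it is a single constitutional isomer that leaves one unique phenol, the future O1.

Step 2
Reactants: 2 3,5-bis(methoxymethoxy)phenol; 3 3-chloro-3-methylbut-1-yne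
Product: 4 1,3-bis(methoxymethoxy)-5-[(2-methylbut-3-yn-2-yl)oxy]benzene
Conditions: CuCl2·2H2O (1 mol%), DBU, MeCN, 0 °C
Reagents that add atoms: none
Why: The copper-catalysed O-alkylation of phenols with tertiary propargylic chlorides should etherify the only free phenol under mild basic conditions that leave the MOM acetals untouched.

Step 3
Reactants: 4 1,3-bis(methoxymethoxy)-5-[(2-methylbut-3-yn-2-yl)oxy]benzene
Product: 5 1,3-bis(methoxymethoxy)-5-[(2-methylbut-3-en-2-yl)oxy]benzene
Conditions: H2 (1 atm), Pd/CaCO3 poisoned with Pb(OAc)2, quinoline, EtOAc, 20 °C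
Reagents that add atoms: none
Why: Lindlar-type semi-hydrogenation should stop at the vinyl stage and give a 1,1-dimethylallyl aryl ether that has no hydrogen alpha to oxygen, so it cannot undergo Wittig rearrangement in the lithiation steps.

Step 4
Reactants: 5 1,3-bis(methoxymethoxy)-5-[(2-methylbut-3-en-2-yl)oxy]benzene; 6 geranyl bromide
Product: 9 2-geranyl-1,3-bis(methoxymethoxy)-5-[(2-methylbut-3-en-2-yl)oxy]benzene, via aryllithium 7 (not isolated), via arylcopper 8 (not isolated)
Conditions: n-BuLi, THF, 0 °C; CuBr·SMe2, −78 °C; 6, −78 °C to 0 °C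
Reagents that add atoms: none
Why: Directed ortho-metalation should occur at the carbon flanked by the two MOM ethers (cooperative chelation, the bulky tertiary ether does not direct), and the derived arylcopper should displace the primary allylic bromide in the SN2 mode so that the E olefin is kept.

Step 5
Reactants: 9 2-geranyl-1,3-bis(methoxymethoxy)-5-[(2-methylbut-3-en-2-yl)oxy]benzene; 10 N-methoxy-N-methylacetamide
Product: 13 1-{3-geranyl-2,4-bis(methoxymethoxy)-6-[(2-methylbut-3-en-2-yl)oxy]phenyl}ethanone, via aryllithium 11 (not isolated), via lithium hemiaminal 12 (not isolated)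
Conditions: s-BuLi, TMEDA, THF, −78 °C; 10, −78 °C to 0 °C; H2O
Reagents that add atoms: none
Why: A second directed ortho-metalation can only take place at one of the two equivalent remaining ring positions, next to a MOM ether, and acylation of the aryllithium with the Weinreb amide should stop at the ketone stage through the chelated tetrahedral adduct 12.

Step 6
Reactants: 13 1-{3-geranyl-2,4-bis(methoxymethoxy)-6-[(2-methylbut-3-en-2-yl)oxy]phenyl}ethanone
Product: 15 1-[3-geranyl-6-hydroxy-2,4-bis(methoxymethoxy)-5-prenylphenyl]ethanone, via dienone 14 (not isolated)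
Conditions: N,N-diethylaniline, 130 °C
Reagents that add atoms: none
Why: The aromatic Claisen rearrangement of the 1,1-dimethylallyl ether should deliver the allyl terminus to the only free ortho carbon (the other bears the acetyl group), which turns the branched unit into the linear prenyl group and, after tautomerisation of dienone 14, frees O1–H as the single phenol, hydrogen-bonded to the ketone.

Step 7
Reactants: 15 1-[3-geranyl-6-hydroxy-2,4-bis(methoxymethoxy)-5-prenylphenyl]ethanone; 16 N,N-dimethylformamide dimethyl acetal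
Product: 18 6-geranyl-5,7-bis(methoxymethoxy)-8-prenyl-4H-chromen-4-one, via enaminone 17 (not isolated)
Conditions: 16, toluene, 100 °C; then AcOH, CH2Cl2, 40 °C
Reagents that add atoms: none
Why: Condensation of the methyl ketone with the amide acetal should give the enaminone, and mild acid should trigger conjugate addition of the only free phenol followed by loss of dimethylamine (enaminone chromone synthesis), so ring C closes through O1 without regiochemical ambiguity.

Step 8
Reactants: 19 5-methoxybenzene-1,3-diol
Product: 20 1-methoxy-3,5-bis(methoxymethoxy)benzene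
Conditions: NaH, MOMCl, DMF, 0 °C to 20 °C
Reagents that add atoms: chloromethyl methyl ether (MOMCl), COCCl
Why: Standard Williamson-type MOM protection of both phenols should give the arene whose C–H between the two acetal oxygens is the preferred site of the directed metalation used in step 9.

Step 9
Reactants: 18 6-geranyl-5,7-bis(methoxymethoxy)-8-prenyl-4H-chromen-4-one; 20 1-methoxy-3,5-bis(methoxymethoxy)benzene
Product: 26 (2R,3R)-6-geranyl-3-hydroxy-2-[4-methoxy-2,6-bis(methoxymethoxy)phenyl]-5,7-bis(methoxymethoxy)-8-prenyl-2,3-dihydro-4H-chromen-4-one, via aryllithium 21 (not isolated), via arylzinc chloride 22 (not isolated), via silyl enol ether 23 (not isolated), via silyloxy epoxide 24 (not isolated), via silyloxy ketone 25 (not isolated)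
Conditions: 20 (1.5 equiv), n-BuLi, THF, 0 °C; ZnCl2, 20 °C; 18, [RhCl((S)-BINAP)]2 (3 mol% of monovalent rhodium), Me3SiCl, THF, 20 °C; DMDO in acetone, −78 °C, added in portions until 23 is consumed; aq. citric acid, 0 °C
Reagents that add atoms: dimethyldioxirane (DMDO), CC1(C)OO1
Why: Proposed new method: arylzinc chloride 22 should transmetalate to the chloro(BINAP)rhodium complex, the aryl–rhodium species should add across C2=C3 of the chromone with the aryl group going to C2, and Me3SiCl should silylate the oxa-π-allyl rhodium enolate to give enol ether 23 and return the rhodium chloride; DMDO should then epoxidise the C3=C4 enol ether to 24, which collapses by 1,4-silyl shift to silyloxy ketone 25 (Rubottom oxidation) and is desilylated on work-up. The closest known reaction types are the rhodium–BINAP-catalysed asymmetric 1,4-addition of arylzinc chlorides to 4-pyridones and 4-quinolones in the presence of Me3SiCl, the rhodium-catalysed asymmetric 1,4-addition of arylboronic acids to chromones, and the Rubottom oxidation of flavanone silyl enol ethers; their fusion in one flask and the use of an aryl donor with two ortho oxygen substituents are the unprecedented parts. No ring is closed: the flat γ-pyranone ring C is converted into the dihydropyranone of the target. C2 is set by the chiral ligand on rhodium (catalyst control), and C3 by the C2 aryl group, whose two ortho substituents shield one face of the enol ether so that oxygen should enter anti and give the 2,3-trans product, which is also the thermodynamically preferred isomer. The step needs 1,4- over 1,2-addition (secured by the soft aryl–rhodium species and the unsubstituted C2), enantioface selection (ligand), and oxidation of the enol ether in preference to the three trisubstituted olefins (secured by the much higher nucleophilicity of the tetrasubstituted silyl enol ether toward DMDO at −78 °C and by titrating the oxidant).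

Step 10
Reactants: 26 (2R,3R)-6-geranyl-3-hydroxy-2-[4-methoxy-2,6-bis(methoxymethoxy)phenyl]-5,7-bis(methoxymethoxy)-8-prenyl-2,3-dihydro-4H-chromen-4-one
Product: 27 (2R,3R)-2-(2,6-dihydroxy-4-methoxyphenyl)-6-geranyl-3,5,7-trihydroxy-8-prenyl-2,3-dihydro-4H-chromen-4-one
Conditions: 3 M HCl, MeOH, 45 °C, argon
Reagents that add atoms: none
Why: Acid-catalysed acetal exchange in methanol should remove the four aryl MOM ethers as dimethoxymethane under conditions used for prenylated flavonoids, and neither stereocentre is touched because C3 is not enolised by dilute acid and the 2,3-trans arrangement is the thermodynamically preferred one.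

**Compound list**

1 | phloroglucinol | Oc1cc(O)cc(O)c1 | starting material
2 | 3,5-bis(methoxymethoxy)phenol | COCOc1cc(O)cc(OCOC)c1 | intermediate
3 | 3-chloro-3-methylbut-1-yne | CC(C)(Cl)C#C | starting material
4 | 1,3-bis(methoxymethoxy)-5-[(2-methylbut-3-yn-2-yl)oxy]benzene | COCOc1cc(OCOC)cc(OC(C)(C)C#C)c1 | intermediate
5 | 1,3-bis(methoxymethoxy)-5-[(2-methylbut-3-en-2-yl)oxy]benzene | COCOc1cc(OCOC)cc(OC(C)(C)C=C)c1 | intermediate
6 | geranyl bromide, (2E)-1-bromo-3,7-dimethylocta-2,6-diene | BrC/C=C(\C)CCC=C(C)C | starting material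
7 | aryllithium: {2,6-bis(methoxymethoxy)-4-[(2-methylbut-3-en-2-yl)oxy]phenyl}lithium | COCOc1cc(OC(C)(C)C=C)cc(OCOC)c1[Li] | intermediate
8 | arylcopper: {2,6-bis(methoxymethoxy)-4-[(2-methylbut-3-en-2-yl)oxy]phenyl}copper | COCOc1cc(OC(C)(C)C=C)cc(OCOC)c1[Cu] | intermediate
9 | 2-geranyl-1,3-bis(methoxymethoxy)-5-[(2-methylbut-3-en-2-yl)oxy]benzene | C=CC(C)(C)Oc1cc(OCOC)c(C/C=C(\C)CCC=C(C)C)c(OCOC)c1 | intermediate
10 | N-methoxy-N-methylacetamide | CC(=O)N(C)OC | starting material
11 | aryllithium of 9, lithium on the ring carbon between the allyl ether and a MOM ether | C=CC(C)(C)Oc1cc(OCOC)c(C/C=C(\C)CCC=C(C)C)c(OCOC)c1[Li] | intermediate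
12 | lithium hemiaminal: lithium 1-aryl-1-[methoxy(methyl)amino]ethanolate from 11 and 10 | [Li+].CC([O-])(N(C)OC)c1c(OC(C)(C)C=C)cc(OCOC)c(C/C=C(\C)CCC=C(C)C)c1OCOC | intermediate
13 | 1-{3-geranyl-2,4-bis(methoxymethoxy)-6-[(2-methylbut-3-en-2-yl)oxy]phenyl}ethanone | CC(=O)c1c(OC(C)(C)C=C)cc(OCOC)c(C/C=C(\C)CCC=C(C)C)c1OCOC | intermediate
14 | dienone: 2-acetyl-4-geranyl-3,5-bis(methoxymethoxy)-6-prenylcyclohexa-2,4-dien-1-one (racemic at C6) | CC(=O)C1=C(OCOC)C(C/C=C(\C)CCC=C(C)C)=C(OCOC)C(CC=C(C)C)C1=O | intermediate
15 | 1-[3-geranyl-6-hydroxy-2,4-bis(methoxymethoxy)-5-prenylphenyl]ethanone | CC(=O)c1c(O)c(CC=C(C)C)c(OCOC)c(C/C=C(\C)CCC=C(C)C)c1OCOC | intermediate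
16 | N,N-dimethylformamide dimethyl acetal | COC(OC)N(C)C | starting material
17 | enaminone: (2E)-3-(dimethylamino)-1-[3-geranyl-6-hydroxy-2,4-bis(methoxymethoxy)-5-prenylphenyl]prop-2-en-1-one | CN(C)/C=C/C(=O)c1c(O)c(CC=C(C)C)c(OCOC)c(C/C=C(\C)CCC=C(C)C)c1OCOC | intermediate
18 | 6-geranyl-5,7-bis(methoxymethoxy)-8-prenyl-4H-chromen-4-one | O=c1ccoc2c(CC=C(C)C)c(OCOC)c(C/C=C(\C)CCC=C(C)C)c(OCOC)c12 | intermediate
19 | 5-methoxybenzene-1,3-diol | COc1cc(O)cc(O)c1 | starting material
20 | 1-methoxy-3,5-bis(methoxymethoxy)benzene | COCOc1cc(OC)cc(OCOC)c1 | intermediate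
21 | aryllithium: [4-methoxy-2,6-bis(methoxymethoxy)phenyl]lithium | COCOc1cc(OC)cc(OCOC)c1[Li] | intermediate
22 | arylzinc chloride: chloro[4-methoxy-2,6-bis(methoxymethoxy)phenyl]zinc | COCOc1cc(OC)cc(OCOC)c1[Zn]Cl | intermediate
23 | silyl enol ether: (2S)-6-geranyl-2-[4-methoxy-2,6-bis(methoxymethoxy)phenyl]-5,7-bis(methoxymethoxy)-8-prenyl-4-(trimethylsilyloxy)-2H-chromene | COc1cc(OCOC)c([C@H]2Oc3c(CC=C(C)C)c(OCOC)c(C/C=C(\C)CCC=C(C)C)c(OCOC)c3C(O[Si](C)(C)C)=C2)c(OCOC)c1 | intermediate
24 | silyloxy epoxide: 3,4-epoxide of 23 with the trimethylsilyloxy group on C4 and the epoxide oxygen on the ring face opposite to the C2 aryl group | COc1cc(OCOC)c([C@H]2Oc3c(CC=C(C)C)c(OCOC)c(C/C=C(\C)CCC=C(C)C)c(OCOC)c3[C@]4(O[Si](C)(C)C)O[C@H]24)c(OCOC)c1 | intermediate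
25 | silyloxy ketone: (2R,3R)-3-(trimethylsilyloxy) ether of 26, 2,3-trans | COc1cc(OCOC)c([C@H]2Oc3c(CC=C(C)C)c(OCOC)c(C/C=C(\C)CCC=C(C)C)c(OCOC)c3C(=O)[C@@H]2O[Si](C)(C)C)c(OCOC)c1 | intermediate
26 | (2R,3R)-6-geranyl-3-hydroxy-2-[4-methoxy-2,6-bis(methoxymethoxy)phenyl]-5,7-bis(methoxymethoxy)-8-prenyl-2,3-dihydro-4H-chromen-4-one | COc1cc(OCOC)c([C@H]2Oc3c(CC=C(C)C)c(OCOC)c(C/C=C(\C)CCC=C(C)C)c(OCOC)c3C(=O)[C@@H]2O)c(OCOC)c1 | intermediate
27 | (2R,3R)-2-(2,6-dihydroxy-4-methoxyphenyl)-6-geranyl-3,5,7-trihydroxy-8-prenyl-2,3-dihydro-4H-chromen-4-one | COc1cc(O)c([C@H]2Oc3c(CC=C(C)C)c(O)c(C/C=C(\C)CCC=C(C)C)c(O)c3C(=O)[C@@H]2O)c(O)c1 | target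

**Step count and risks**

Total step count: 10. Longest linear sequence: 9 steps (steps 1 to 7, then 9 and 10); step 8 is the one-step branch for ring B.

Steps most likely to fail:

Step 9 (Proposed new method). What may go wrong:
- slow aryl transfer from zinc to rhodium and slow insertion, because both ortho positions of the aryl donor are substituted;
- insufficient enantioface discrimination;
- over-oxidation of the side-chain olefins by the dioxirane;
- cleavage of MOM acetals by Me3SiCl and ZnCl2.

The fallback uses known chemistry and closes ring C at O1–C2 instead; it sets out from 15 and 20 and comes back to the route at 26. Arene 20 is lithiated (n-BuLi, THF, 0 °C) and formylated with DMF to give 4-methoxy-2,6-bis(methoxymethoxy)benzaldehyde F1. Claisen–Schmidt condensation of this aldehyde with hydroxy ketone 15 (KOH, EtOH, 20 °C) should give the E-configured 2'-hydroxychalcone F2. Its phenol is silylated (TBSOTf, 2,6-lutidine, CH2Cl2, 0 °C) to the silyl ether F3. Juliá–Colonna epoxidation (poly-L-leucine, urea–H2O2, DBU, THF) should then give the (αR,βS)-epoxy ketone F4, the enone being the only olefin that reacts with a nucleophilic peroxide. Desilylation (TBAF, AcOH, THF, 0 °C) frees O1–H, which should open the epoxide at the benzylic carbon in the 6-endo mode with inversion (completed with a trace of camphorsulfonic acid if needed) to give the 2,3-trans compound 26.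

Step 5. What may go wrong:
- competing lateral deprotonation at the benzylic-allylic CH2 of the geranyl chain;
- intramolecular SN2' transfer of the allyl unit to the lithiated carbon;
- attack of the alkyllithium on the allyl ether.

The fallback avoids any lithiation next to the allyl ether; it sets out from 9 and comes back at 15. Heating 9 (N,N-diethylaniline, 130 °C) should effect the Claisen rearrangement first and give 4-geranyl-3,5-bis(methoxymethoxy)-2-prenylphenol F5. Magnesium-mediated ortho-formylation (MgCl2, Et3N, paraformaldehyde, MeCN, reflux) at the only free ortho carbon gives 3-geranyl-6-hydroxy-2,4-bis(methoxymethoxy)-5-prenylbenzaldehyde F6. Addition of MeMgBr (THF, 0 °C) gives the benzylic alcohol 1-[3-geranyl-6-hydroxy-2,4-bis(methoxymethoxy)-5-prenylphenyl]ethanol F7, and oxidation of the benzylic alcohol (MnO2, CH2Cl2, 20 °C) gives 15.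

Step 10. What may go wrong:
- acid-promoted cyclisation of the prenyl or geranyl olefins onto the neighbouring phenols;
- C2 epimerisation through reversible opening of ring C.

The fallback replaces Brønsted-acid hydrolysis by silyl transfer; it sets out from 26 and comes back at 27. Treatment of 26 with Me3SiOTf and 2,2'-bipyridyl (CH2Cl2, 0 °C) should exchange the four aryl MOM groups for trimethylsilyl groups and silylate the C3 hydroxyl, giving the pentakis(trimethylsilyl) ether F8. Neutral hydrolysis (H2O, MeOH, 20 °C) then gives 27 without exposure of the side chains to strong acid.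

**Further compounds**

F1 | step 9 | 4-methoxy-2,6-bis(methoxymethoxy)benzaldehyde | COc1cc(OCOC)c(C=O)c(OCOC)c1
F2 | step 9 | (2E)-1-[3-geranyl-6-hydroxy-2,4-bis(methoxymethoxy)-5-prenylphenyl]-3-[4-methoxy-2,6-bis(methoxymethoxy)phenyl]prop-2-en-1-one | O=C(/C=C/c1c(OCOC)cc(OC)cc1OCOC)c2c(O)c(CC=C(C)C)c(OCOC)c(C/C=C(\C)CCC=C(C)C)c2OCOC
F3 | step 9 | tert-butyldimethylsilyl ether of F2 at the phenol oxygen | O=C(/C=C/c1c(OCOC)cc(OC)cc1OCOC)c2c(O[Si](C)(C)C(C)(C)C)c(CC=C(C)C)c(OCOC)c(C/C=C(\C)CCC=C(C)C)c2OCOC
F4 | step 9 | {(2R,3S)-3-[4-methoxy-2,6-bis(methoxymethoxy)phenyl]oxiran-2-yl}[2-(tert-butyldimethylsilyloxy)-5-geranyl-4,6-bis(methoxymethoxy)-3-prenylphenyl]methanone | O=C([C@@H]1O[C@H]1c2c(OCOC)cc(OC)cc2OCOC)c3c(O[Si](C)(C)C(C)(C)C)c(CC=C(C)C)c(OCOC)c(C/C=C(\C)CCC=C(C)C)c3OCOC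
F5 | step 5 | 4-geranyl-3,5-bis(methoxymethoxy)-2-prenylphenol | Oc1cc(OCOC)c(C/C=C(\C)CCC=C(C)C)c(OCOC)c1CC=C(C)C
F6 | step 5 | 3-geranyl-6-hydroxy-2,4-bis(methoxymethoxy)-5-prenylbenzaldehyde | O=Cc1c(O)c(CC=C(C)C)c(OCOC)c(C/C=C(\C)CCC=C(C)C)c1OCOC
F7 | step 5 | 1-[3-geranyl-6-hydroxy-2,4-bis(methoxymethoxy)-5-prenylphenyl]ethanol (racemic) | CC(O)c1c(O)c(CC=C(C)C)c(OCOC)c(C/C=C(\C)CCC=C(C)C)c1OCOC
F8 | step 10 | (2R,3R)-pentakis(trimethylsilyl) ether of 27 (all five hydroxyls silylated) | COc1cc(O[Si](C)(C)C)c([C@H]2Oc3c(CC=C(C)C)c(O[Si](C)(C)C)c(C/C=C(\C)CCC=C(C)C)c(O[Si](C)(C)C)c3C(=O)[C@@H]2O[Si](C)(C)C)c(O[Si](C)(C)C)c1
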